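The reagent is the partner that starting material needs, and the runs midnight and dusk show how far a charge of it goes; the flasks teal and amber are to be told from those runs.

| setting | midnight | dusk | teal | amber |
|---|---|---|---|---|
| starting material | 0.010 M | 0.010 M | 0.010 M | 0.010 M |
| reagent | 3.5 mM | 5.2 mM | 7.00 mM | 7.00 mM |
| temperature | 68 °C | 84 °C | 70 °C | 80 °C |
| remark | run made earlier | run made earlier |  |  |
| time |  |  | 5.0 h | 5.0 h |

midnight run (percent of the starting material charged)

| time / h | intermediate A / % | intermediate B / % | starting material / % | intermediate C / % | product / % |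
|---|---|---|---|---|---|
| 0.333 | 15.7 | 0.9 | 81.2 | 0.2 | 1.8 |
| 0.500 | 18.5 | 1.5 | 77.1 | 1.1 | 1.7 |
| 0.667 | 20.9 | 2.2 | 73.4 | 3.7 | 0.7 |
| 1.00 | 21.5 | 1.7 | 69.5 | 4.7 | 0.6 |
| 1.50 | 20.2 | 2.1 | 67.7 | 10.1 | 0.8 |
| 2.50 | 15.1 | 1.5 | 65.5 | 17.4 | 0 |
| 4.00 | 8.3 | 1.2 | 65.0 | 25.1 | 0.1 |

dusk run (percent of the starting material charged)

| time / min | intermediate A / % | intermediate B / % | starting material / % | intermediate C / % | product / % |
|---|---|---|---|---|---|
| 10.0 | 24.2 | 1.9 | 68.0 | 5.0 | 1.8 |
| 15.0 | 26.0 | 3.3 | 61.6 | 8.3 | 1.3 |
| 20.0 | 26.6 | 2.9 | 57.9 | 12.4 | 0.8 |
| 30.0 | 23.0 | 2.8 | 53.0 | 20.3 | 0 |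
| 50.0 | 15.8 | 2.4 | 48.6 | 31.9 | 0 |
| 80.0 | 8.7 | 2.0 | 48.0 | 40.8 | 0 |
| 120 | 5.2 | 1.7 | 48.1 | 44.8 | 0 |

(each reading ± 0.5 percentage points)

- a reading or a percentage of product counts all its forms, free or not

- which of these there is most of at the end, counted by the starting material in it, teal (intermediate A / starting material / intermediate C / intermediate B)
- which of these there is most of at the end, counted by the starting material in it, amber (intermediate A / starting material / intermediate C / intermediate B)
- final amount of the leader among these, as a percentage of the starting material charged, in teal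
- final amount of the leader among these, as a percentage of the starting material charged, in amber

1. Starting material stops falling in both runs while plenty of it remains: midnight has lost 35.0 % by its last reading and dusk 51.9 %, while the charges of reagent over starting material are 35.0 % and 52.0 %. So the reagent acts as the limiting reagent, one for one. That gives the convertible share, the reagent charged over the starting material charged, which is 70.0 % for teal and for amber, so starting material should stop at 30.0 % in both.

2. At 2.50 h midnight reads 0.5 percentage points above its last reading, a gap of the size of the scatter of 0.5 points, and that time is shorter than the 5.0 h given to teal and amber, so the share should be filled by their end.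

3. Converted material passes through intermediates A and B into intermediate C, while product stays near zero at the late readings. Intermediate C passes the starting material left once its fraction of the converted pool is more than the bar 42.9 %, the point where the two are equal.

4. Intermediate C holds 71.7 % of the pool in midnight at 4.00 h and 86.2 % in dusk at 120 min, both more than the bar, and at those readings it also stands above intermediate A and intermediate B together . Teal runs longer and warmer than midnight , so this reckoning puts its intermediate C above 50.2 %. Amber is cooler than dusk but runs longer, so it comes near 60.3 %.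

5. The forecast names intermediate C in teal and intermediate C in amber, at 58 % and 63 %, and holds the same stopping rule, “it should stop near 30%”; its amber figure stands higher than the reckoning here.

6. The flasks give intermediate C as leader in teal with 57.4 %, and intermediate C in amber with 63.0 %.

    intermediate B ⇌ intermediate C (K = 37.0, k = 0.00140 s⁻¹, Ea = 92.0 kJ mol⁻¹, ΔH = −11.0 kJ mol⁻¹)
    reagent + intermediate A ⇌ product (K = 67.0 M⁻¹, k = 0.330 M⁻¹ s⁻¹, Ea = 61.0 kJ mol⁻¹, ΔH = −82.0 kJ mol⁻¹)
    intermediate A ⇌ intermediate B (K = 0.620, k = 1.80 × 10⁻⁴ s⁻¹, Ea = 116 kJ mol⁻¹, ΔH = −48.0 kJ mol⁻¹)
    crystals ⇌ product, rate k4*(cs4 - [product]) while solid is left; crystals form when [product] > cs4 (solubility = 5.80 mM, k = 0.0120 s⁻¹)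
    starting material + reagent → intermediate A (k = 0.0880 M⁻¹ s⁻¹, Ea = 62.0 kJ mol⁻¹)
    (constants at 70 °C)

Starting material ends at 30.4 % in teal and 30.0 % in amber, where the convertible share of 70.0 % left room for 30.0 %. The main reason intermediate C leads in amber is the falling back of product to reagent and intermediate A: with that step taken away, amber gives 18.4 % of intermediate C instead of 63.0 % and the leader changes. A neighbour of amber charged with 0.0028 M of reagent has a convertible share of 28.0 %, which puts its bar at 257 % of its pool and its starting material at 72.0 %. That neighbour ends with starting material leading at 72.0 %, and intermediate C at 25.2 %.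

All runs are calculated from invented constants; noise was put on by code.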